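**Strategy.** Ring C of the flavanone is cut at two bonds, O1–C8a and C4–C4a. O1, C2, C3 and C4 then form an enantioenriched (S)-4-aryl-β-lactone, and C4a/C8a become the two carbons of a 3,5-bis(benzyloxy)benzyne. The key step inserts this aryne into the acyl C–O bond of the lactone: in one operation the four-membered ring grows to the six-membered pyranone, ring A is fused on, and the C2 stereocentre is carried over untouched. It exploits the 1,3-relationship of O1 and the C4 carbonyl and the 5-oxygen of ring A, which steers the aryne regiochemistry. Suzuki coupling at C5' with 6-iodoapigenin dibenzyl ether and hydrogenolysis finish the synthesis.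

Key step: step 5

Remark: the biaryl axis carries no stereodescriptor and is treated as freely rotating; only C2 is controlled.
Remark: O-trimethylsilylquinidine is assumed to be the pseudoenantiomer that gives the (S)-lactone in step 4; if the sense of induction is the reverse, O-trimethylsilylquinine takes its place.

**Route**

Step 1
Reactants: 1 3,5-bis(benzyloxy)phenol
Product: 2 3,5-bis(benzyloxy)-2-bromophenol
Conditions: NBS, CH2Cl2, −78 °C to 25 °C
Reagents that add atoms: N-bromosuccinimide, O=C1CCC(=O)N1Br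
Why: Electrophilic aromatic bromination; at low temperature the free phenol should direct NBS to its ortho position, the site between the two benzyloxy groups being the more hindered one.

Step 2
Reactants: 2 3,5-bis(benzyloxy)-2-bromophenol
Product: 5 3,5-bis(benzyloxy)-2-(trimethylsilyl)phenyl trifluoromethanesulfonate, via aryl trimethylsilyl ether 3 (not isolated), via lithium 2-silylphenoxide 4 (not isolated)
Conditions: HMDS, THF, 70 °C; then n-BuLi, THF, −78 °C; then Tf2O, −78 to 0 °C
Reagents that add atoms: hexamethyldisilazane, C[Si](C)(C)N[Si](C)(C)C; trifluoromethanesulfonic anhydride, O=S(=O)(OS(=O)(=O)C(F)(F)F)C(F)(F)F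
Why: O-silylation, bromine–lithium exchange with retro-Brook (1,3 O-to-C) silyl migration and O-triflation of the liberated phenoxide is the standard one-pot route to ortho-silylaryl triflates.

Step 3
Reactants: 6 5-bromo-3,4-dihydroxybenzaldehyde
Product: 7 3,4-bis(benzyloxy)-5-bromobenzaldehyde
Conditions: BnBr, K2CO3, DMF, 60 °C
Reagents that add atoms: benzyl bromide, BrCc1ccccc1
Why: Williamson ether synthesis; both catechol hydroxyls are alkylated under standard conditions and the aldehyde is inert.

Step 4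
Reactants: 7 3,4-bis(benzyloxy)-5-bromobenzaldehyde
Product: 8 (S)-4-[3,4-bis(benzyloxy)-5-bromophenyl]oxetan-2-one
Conditions: AcCl, i-Pr2NEt, O-trimethylsilylquinidine (10 mol%), LiClO4, CH2Cl2/Et2O, −78 °C
Reagents that add atoms: acetyl chloride, CC(Cl)=O
Why: Catalytic asymmetric ketene–aldehyde [2+2] cyclocondensation: the alkaloid forms a chiral ammonium enolate from ketene generated in situ, LiClO4 activates the aldehyde, and catalyst-controlled facial attack should set the (S) centre, while the meta-bromine tempers the donor ability of the aryl group and so helps the benzylic lactone to survive.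

Step 5
Reactants: 8 (S)-4-[3,4-bis(benzyloxy)-5-bromophenyl]oxetan-2-one; 5 3,5-bis(benzyloxy)-2-(trimethylsilyl)phenyl trifluoromethanesulfonate
Product: 10 (S)-5,7-bis(benzyloxy)-2-[3,4-bis(benzyloxy)-5-bromophenyl]chroman-4-one, via 3,5-bis(benzyloxy)benzyne 9 (not isolated)
Conditions: KF, 18-crown-6, THF, 25 °C, slow addition of 5
Reagents that add atoms: none
Why: Proposed new method: fluoride unmasks aryne 9; the ring oxygen of the strained lactone (poorly conjugated with its carbonyl; equivalently the alkoxide of a transient fluoride-opened acyl fluoride) adds to the aryne carbon remote from the flanking benzyloxy group, and the aryl anion formed beside that benzyloxy group attacks the acyl carbon, the tetrahedral intermediate collapsing with cleavage of the acyl C–O bond. The closest known reaction type is aryne sigma-insertion into the N–C(=O) bond of β-lactams and cyclic ureas (two-carbon ring expansion) and into the O–C(=O) bond of carboxylic acids. The pyranone ring is closed by 4-exo-trig attack of the aryl anion on the lactone carbonyl followed by fragmentation of the four-membered oxete-type intermediate, so the oxetanone grows by the two aryne carbons into six-membered ring C. No new stereocentre is formed: C2 is the lactone C4, whose C–O and C–C bonds are never broken, so the (S) configuration should be carried over with retention. The step needs regioselective aryne capture (O at C8a, acyl at C4a), which the inductive bias of the 3-benzyloxy group on the aryne secures, and it needs the lactone to resist base-induced E1cB opening to the cinnamate (a path to racemic product through the chalcone), which mild fluoride at ambient temperature and slow aryne release should ensure.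

Step 6
Reactants: 10 (S)-5,7-bis(benzyloxy)-2-[3,4-bis(benzyloxy)-5-bromophenyl]chroman-4-one
Product: 11 (S)-5,7-bis(benzyloxy)-2-[3,4-bis(benzyloxy)-5-(4,4,5,5-tetramethyl-1,3,2-dioxaborolan-2-yl)phenyl]chroman-4-one
Conditions: B2pin2, Pd(dppf)Cl2, KOAc, 1,4-dioxane, 80 °C
Reagents that add atoms: bis(pinacolato)diboron, CC1(C)OB(B2OC(C)(C)C(C)(C)O2)OC1(C)C
Why: Miyaura borylation of the aryl bromide; the weak base KOAc should leave base-sensitive ring C and its C2 centre untouched.

Step 7
Reactants: 12 apigenin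
Product: 13 7-(benzyloxy)-2-[4-(benzyloxy)phenyl]-5-hydroxy-4H-chromen-4-one
Conditions: BnBr (2.2 equiv), K2CO3, DMF, 25 °C
Reagents that add atoms: benzyl bromide, BrCc1ccccc1
Why: Williamson ether synthesis; the 5-OH is hydrogen-bonded to the C4 carbonyl and is the least reactive, so the 7- and 4'-hydroxyls should be benzylated selectively.

Step 8
Reactants: 13 7-(benzyloxy)-2-[4-(benzyloxy)phenyl]-5-hydroxy-4H-chromen-4-one
Product: 14 7-(benzyloxy)-2-[4-(benzyloxy)phenyl]-5-hydroxy-6-iodo-4H-chromen-4-one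
Conditions: BnMe3N·ICl2, CaCO3, CH2Cl2/MeOH, 25 °C
Reagents that add atoms: benzyltrimethylammonium dichloroiodate, C[N+](C)(C)Cc1ccccc1.Cl[I-]Cl
Why: Electrophilic aromatic iodination; the free 5-OH should direct the dichloroiodate to its ortho position C6 (flanked by both oxygens) over C8, and CaCO3 buffers the HCl formed.

Step 9
Reactants: 11 (S)-5,7-bis(benzyloxy)-2-[3,4-bis(benzyloxy)-5-(4,4,5,5-tetramethyl-1,3,2-dioxaborolan-2-yl)phenyl]chroman-4-one; 14 7-(benzyloxy)-2-[4-(benzyloxy)phenyl]-5-hydroxy-6-iodo-4H-chromen-4-one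
Product: 15 6-{2,3-bis(benzyloxy)-5-[(2S)-5,7-bis(benzyloxy)-4-oxochroman-2-yl]phenyl}-7-(benzyloxy)-2-[4-(benzyloxy)phenyl]-5-hydroxy-4H-chromen-4-one
Conditions: Pd(OAc)2, SPhos, K3PO4, THF/H2O, 40 °C
Reagents that add atoms: none
Why: Suzuki–Miyaura coupling; boron sits on the mono-ortho-alkoxy ring to avoid protodeboronation, SPhos suits tri-ortho-substituted biaryls, and the mild temperature should limit base-induced opening of ring C so that C2 is retained.

Step 10
Reactants: 15 6-{2,3-bis(benzyloxy)-5-[(2S)-5,7-bis(benzyloxy)-4-oxochroman-2-yl]phenyl}-7-(benzyloxy)-2-[4-(benzyloxy)phenyl]-5-hydroxy-4H-chromen-4-one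
Product: 16 (2S)-2-{3,4-dihydroxy-5-[5,7-dihydroxy-2-(4-hydroxyphenyl)-4-oxo-4H-chromen-6-yl]phenyl}-5,7-dihydroxychroman-4-one (CNP0176432.1)
Conditions: H2 (1 atm), palladium on carbon (Pd/C, 10 wt%), THF/MeOH, 25 °C
Reagents that add atoms: none
Why: Hydrogenolysis of the six benzyl ethers under neutral conditions; the flavone C2=C3 bond, both carbonyls and the benzylic C2–O bond should survive at ambient pressure if hydrogen uptake is monitored, and C2 is not epimerised.

**Compound list**

1 | 3,5-bis(benzyloxy)phenol | Oc1cc(OCc2ccccc2)cc(OCc2ccccc2)c1 | starting material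
2 | 3,5-bis(benzyloxy)-2-bromophenol | Oc1cc(OCc2ccccc2)cc(OCc2ccccc2)c1Br | intermediate
3 | [3,5-bis(benzyloxy)-2-bromophenoxy]trimethylsilane | C[Si](C)(C)Oc1cc(OCc2ccccc2)cc(OCc2ccccc2)c1Br | intermediate
4 | lithium 3,5-bis(benzyloxy)-2-(trimethylsilyl)phenoxide | [Li+].[O-]c1cc(OCc2ccccc2)cc(OCc2ccccc2)c1[Si](C)(C)C | intermediate
5 | 3,5-bis(benzyloxy)-2-(trimethylsilyl)phenyl trifluoromethanesulfonate | C[Si](C)(C)c1c(OS(=O)(=O)C(F)(F)F)cc(OCc2ccccc2)cc1OCc1ccccc1 | intermediate
6 | 5-bromo-3,4-dihydroxybenzaldehyde | O=Cc1cc(O)c(O)c(Br)c1 | starting material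
7 | 3,4-bis(benzyloxy)-5-bromobenzaldehyde | O=Cc1cc(OCc2ccccc2)c(OCc2ccccc2)c(Br)c1 | intermediate
8 | (S)-4-[3,4-bis(benzyloxy)-5-bromophenyl]oxetan-2-one | O=C1C[C@@H](c2cc(OCc3ccccc3)c(OCc3ccccc3)c(Br)c2)O1 | intermediate
9 | 3,5-bis(benzyloxy)benzyne | C1#CC(OCc2ccccc2)=CC(OCc2ccccc2)=C1 | intermediate
10 | (S)-5,7-bis(benzyloxy)-2-[3,4-bis(benzyloxy)-5-bromophenyl]chroman-4-one | O=C1C[C@@H](c2cc(OCc3ccccc3)c(OCc3ccccc3)c(Br)c2)Oc2cc(OCc3ccccc3)cc(OCc3ccccc3)c21 | intermediate
11 | (S)-5,7-bis(benzyloxy)-2-[3,4-bis(benzyloxy)-5-(4,4,5,5-tetramethyl-1,3,2-dioxaborolan-2-yl)phenyl]chroman-4-one | O=C1C[C@@H](c2cc(OCc3ccccc3)c(OCc3ccccc3)c(B3OC(C)(C)C(C)(C)O3)c2)Oc2cc(OCc3ccccc3)cc(OCc3ccccc3)c21 | intermediate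
12 | apigenin (5,7-dihydroxy-2-(4-hydroxyphenyl)-4H-chromen-4-one) | O=c1cc(-c2ccc(O)cc2)oc2cc(O)cc(O)c12 | starting material
13 | 7-(benzyloxy)-2-[4-(benzyloxy)phenyl]-5-hydroxy-4H-chromen-4-one | O=c1cc(-c2ccc(OCc3ccccc3)cc2)oc2cc(OCc3ccccc3)cc(O)c12 | intermediate
14 | 7-(benzyloxy)-2-[4-(benzyloxy)phenyl]-5-hydroxy-6-iodo-4H-chromen-4-one | O=c1cc(-c2ccc(OCc3ccccc3)cc2)oc2cc(OCc3ccccc3)c(I)c(O)c12 | intermediate
15 | 6-{2,3-bis(benzyloxy)-5-[(2S)-5,7-bis(benzyloxy)-4-oxochroman-2-yl]phenyl}-7-(benzyloxy)-2-[4-(benzyloxy)phenyl]-5-hydroxy-4H-chromen-4-one | O=C1C[C@@H](c2cc(OCc3ccccc3)c(OCc3ccccc3)c(-c3c(OCc4ccccc4)cc4oc(-c5ccc(OCc6ccccc6)cc5)cc(=O)c4c3O)c2)Oc2cc(OCc3ccccc3)cc(OCc3ccccc3)c21 | intermediate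
16 | (2S)-2-{3,4-dihydroxy-5-[5,7-dihydroxy-2-(4-hydroxyphenyl)-4-oxo-4H-chromen-6-yl]phenyl}-5,7-dihydroxychroman-4-one | O=C1C[C@@H](c2cc(O)c(O)c(-c3c(O)cc4oc(-c5ccc(O)cc5)cc(=O)c4c3O)c2)Oc2cc(O)cc(O)c21 | target

**Step count and risks**

Total step count: 10. Longest linear sequence: 6 steps (steps 3, 4, 5, 6, 9, 10, from 6 to 16).

Steps most likely to fail:

1. Step 5 (proposed new method). The lactone oxygen may fail to capture the aryne, or capture may occur through the carbonyl oxygen, or the benzylic C–O bond may ionise or the lactone open by E1cB, so that conversion is low or configuration at C2 is eroded. The fallback uses known chemistry, sets out from aldehyde 7 and bromophenol 2 and returns to the route at 10. Aldehyde 7 is converted as in step 4, but with the pseudoenantiomeric alkaloid O-trimethylsilylquinine, into (R)-4-[3,4-bis(benzyloxy)-5-bromophenyl]oxetan-2-one F1. Bromophenol 2 is deprotonated and lithiated (n-BuLi, 2.1 equiv, THF, −78 °C), transmetalated with MgBr2·OEt2 and acylated by F1 at −78 °C. Ring opening at the acyl carbon should give (R)-3-[3,4-bis(benzyloxy)-5-bromophenyl]-1-[2,4-bis(benzyloxy)-6-hydroxyphenyl]-3-hydroxypropan-1-one F2. Mitsunobu cyclisation (PPh3, DIAD, THF, 0 °C) then closes ring C by 6-exo-tet SN2 displacement with inversion and should give (S)-flavanone 10.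

2. Step 9. Base-induced retro-oxa-Michael opening and reclosure of ring C may erode the configuration at C2, and transmetalation at the hindered positions may be slow. The fallback changes to a base-free coupling, sets out from bromide 10 and returns at 15. Bromide 10 is stannylated ((Me3Sn)2, Pd(PPh3)4, toluene, 100 °C) to (S)-5,7-bis(benzyloxy)-2-[3,4-bis(benzyloxy)-5-(trimethylstannyl)phenyl]chroman-4-one F3. Stille coupling of F3 with iodide 14 without added base (Pd2(dba)3, P(t-Bu)3, CuI, DMF, 60 °C) should give 15.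

3. Step 4. The [2+2] cyclocondensation may be sluggish with the electron-rich aldehyde, facial selectivity may be poor, or the benzylic lactone may decarboxylate on isolation. The fallback builds the centre by hydrogenation, sets out from aldehyde 7 and returns at 8.
   - Roskamp homologation (ethyl diazoacetate, SnCl2, CH2Cl2, 25 °C) should give ethyl 3-[3,4-bis(benzyloxy)-5-bromophenyl]-3-oxopropanoate F4.
   - Noyori hydrogenation (H2, 50 atm, RuCl2[(R)-BINAP], EtOH, 50 °C) is expected, by analogy with aroylacetates, to give ethyl (S)-3-[3,4-bis(benzyloxy)-5-bromophenyl]-3-hydroxypropanoate F5.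
   - Saponification (LiOH, THF/H2O, 0 °C) gives (S)-3-[3,4-bis(benzyloxy)-5-bromophenyl]-3-hydroxypropanoic acid F6.
   - Carboxyl-activating lactonisation (PhSO2Cl, pyridine, 0 °C) closes the four-membered ring with retention to give 8.

Further compounds
F1 | step 5 | (R)-4-[3,4-bis(benzyloxy)-5-bromophenyl]oxetan-2-one | O=C1C[C@H](c2cc(OCc3ccccc3)c(OCc3ccccc3)c(Br)c2)O1
F2 | step 5 | (R)-3-[3,4-bis(benzyloxy)-5-bromophenyl]-1-[2,4-bis(benzyloxy)-6-hydroxyphenyl]-3-hydroxypropan-1-one | O=C(C[C@@H](O)c1cc(OCc2ccccc2)c(OCc2ccccc2)c(Br)c1)c1c(O)cc(OCc2ccccc2)cc1OCc1ccccc1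
F3 | step 9 | (S)-5,7-bis(benzyloxy)-2-[3,4-bis(benzyloxy)-5-(trimethylstannyl)phenyl]chroman-4-one | O=C1C[C@@H](c2cc(OCc3ccccc3)c(OCc3ccccc3)c([Sn](C)(C)C)c2)Oc2cc(OCc3ccccc3)cc(OCc3ccccc3)c21
F4 | step 4 | ethyl 3-[3,4-bis(benzyloxy)-5-bromophenyl]-3-oxopropanoate | CCOC(=O)CC(=O)c1cc(OCc2ccccc2)c(OCc2ccccc2)c(Br)c1
F5 | step 4 | ethyl (S)-3-[3,4-bis(benzyloxy)-5-bromophenyl]-3-hydroxypropanoate | CCOC(=O)C[C@H](O)c1cc(OCc2ccccc2)c(OCc2ccccc2)c(Br)c1
F6 | step 4 | (S)-3-[3,4-bis(benzyloxy)-5-bromophenyl]-3-hydroxypropanoic acid | OC(=O)C[C@H](O)c1cc(OCc2ccccc2)c(OCc2ccccc2)c(Br)c1
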